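## Structural features

The target is a benzotropolone: a benzo[7]annulen-5-one with a hydroxyl at C6 next to the C5 carbonyl, and a benzo ring carrying three adjacent hydroxyls at C2, C3 and C4 (C4 peri to the carbonyl, C1 unsubstituted). Annulene C8 is bonded to C2 of a 5,7-dihydroxychroman-3-ol, that is, a pyran ring C fused to a phloroglucinol-type ring A. The only stereocentres are the adjacent chroman carbons C2 and C3, both R, with the tropolone and the C3 hydroxyl cis (the epi arrangement). Chroman C2 is an ether carbon that is also attached to the tropolone, so it can epimerise or ring-open under acid or base and can be hydrogenolysed. Ring A is a very strong carbon nucleophile, and the pyrogallol and tropolone units are oxidation-prone and bind metals. The real difficulty is twofold: to obtain the cis C2/C3 pair, and to build a seven-membered ring at the tropolone oxidation level on a branched, oxygenated sp3 carbon without disturbing that pair. The key step exploits the C8=C9 bond of the seven-membered ring, a trisubstituted styrene-type alkene between the arene-bound C9 and the chroman-bearing C8, which can be closed last from an aryl vinyl group and a 1,1-disubstituted alkene. With oxygen already on C5 and C6, one oxidation after ring closure gives a 1,2-dione that enolises to the tropolone.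

## Logic of the disconnections

**28 from 27.** Cut: the six O–CH2Ph bonds (three on the benzo ring, two on ring A, one at chroman C3). Reason: every hydroxyl must be inert to organolithium, boron, ruthenium and oxidant chemistry, and one neutral operation should free them all. Gain: an air-stable, non-chelating intermediate. Demand: hydrogenolysis must stop before the tropolone ring or the C2–O1 bond is reduced.

**27 from 25 (through 26).** No skeletal bond is cut; the C6 carbonyl level and the C6–C7 π bond are traded for a C6 carbinol and a C7 methylene. Reason: the aromatic ring cannot be closed directly by metathesis, whereas its dihydro ketol can. Gain: the seven-membered ring becomes an ordinary cycloheptenone. Demand: oxidation of a ketol to a dione that then enolises toward C7.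

**25 from 24.** Cut: C8=C9. Reason: it is the only ring bond flanked by no heteroatom, and its two carbons can each end a terminal alkene. Gain: the carbocycle opens to an acyclic diene whose two halves are joined by one C–C bond. Demand: closure of a seven-membered ring to a trisubstituted alkene without migration of the 1,1-disubstituted alkene toward chroman C2.

**24 from 22 and 9.** Cut: C6–C7. Reason: an allyl–carbonyl addition creates the C6 carbinol and the C–C bond together under neutral conditions, so no protecting group is needed at C6. Gain: two fragments of similar size, one holding all stereochemistry, the other all the pyrogallol oxygens. Demand: the allyl donor must add to the aldehyde of 9 and leave its hindered aryl ketone alone.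

**22 from 20 from 19.** Cuts: the bond between the alkene carbon and the boron-bearing methylene, then the C8–B bond. Reason: a terminal alkyne is the smallest robust precursor of a 2-substituted allyl unit. Gain: the chroman fragment is reduced to an ethynyl chroman. Demand: boron must go to the internal alkyne carbon.

**19 from 17 (through 18) from 16.** Cuts: the O–benzyl bond at C3 and the C–Si bond, then C4–C4a. Reason: ring A is nucleophilic enough to open a terminal epoxide at the position ortho to its ether oxygen. Gain: ring C opens to an aryl ether of an epoxy alcohol. Demand: attack must occur at the unsubstituted epoxide carbon (six-membered ring) and leave C2 and C3 untouched.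

**16 from 14 and 15.** Cut: O1–C2. Reason: a phenol can displace an activated propargylic carbinol with inversion, which converts the erythro epoxy alcohol into the threo ether that gives the cis chroman. Gain: ring A is removed as a symmetric phenol. Demand: clean SN2 at a carbinol flanked by alkyne and oxirane.

**14 from 13 from 10 and 11 (through 12).** Cuts: the two C–O bonds of the oxirane, then the bond between carbinol carbon and alkyne carbon. Reason: a racemic vinyl alkynyl carbinol can be resolved and epoxidised in one operation, fixing both future stereocentres. Gain: two commodity chemicals. Demand: a useful rate difference between the enantiomers of 13.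

**9 from 8 from 6 (through 7).** Cuts: the aldehyde oxygen (oxidation of the acetyl methyl), then the aryl–acyl bond. Reason: an aryllithium from a bromide places the two-carbon unit exactly between the vinyl group and the benzyloxy group. Gain: a simple bromostyrene. Demand: halogen–lithium exchange must outrun addition to the styrene.

**6 from 5 from 4 from 3 from 2 from 1.** Cuts: the vinyl C=C, the aldehyde oxidation level, the C–Br bond, the ester reduction and four O–benzyl bonds. Reason: gallic acid already has the three adjacent oxygens and a carbon that becomes annulene C9. Gain: a commodity starting material. Demand: bromination ortho to the hydroxymethyl group, which symmetry makes unambiguous.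

## Other disconnections considered

**Alternative 1:** The cut runs through ring C at C3–C4 and O1–C2. Ring A arrives as hydroxymethyl phenol A2 and the rest as the (Z)-silyl enol ether A4 of a preformed benzotropolonyl ketone. Forward, A2 loses water to quinone methide A3, which A4 traps in an inverse-demand hetero-Diels–Alder reaction to give ketal A1. An ionic reduction at C2 would then have to deliver hydride anti to the C3 benzyloxy group to reach the cis chroman.
- In favour: two bonds and ring C are formed in one step from two large fragments, with the oxygenated enol carbon bonding to O1. On convergence and on bonds formed in the key step it is better than the chosen plan.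
- Against: neither partner has a stereocentre, so the absolute configuration at C3 must come from an external chiral controller acting on a short-lived heterodiene. The C2 cation of the reduction is conjugated with the tropolone and may eliminate to a chromene. The tropolone benzyl ether in A4 can exist as two O-alkyl isomers. A4 requires a complete benzotropolone synthesis of its own.
- Comparison: on structure the chosen plan sets C2 and C3 early, on a five-carbon molecule, with a reagent of known sense. On mechanism both ring closures are of well-understood types and are equal. On step economy the two endgames are about equal, but the unsolved access to A4 makes the alternative longer overall.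

**Alternative 2:** The cut removes two bonds of the seven-membered ring, C6–C7 and C8–C9. Forward, Rh2(OAc)4 converts diazoketone A6 into a cyclic carbonyl ylide that adds across the alkyne of A7 (the 3-O-silyl counterpart of 19) to give oxygen-bridged adduct A5. Acid-promoted opening of the bridge then gives the tropolone.
- In favour: the ethynyl chroman is used as such, with no elaboration of the alkyne; two C–C bonds form at once; the adduct is already at the tropolone oxidation level. On step economy after the alkyne it is better than the chosen plan. The bridgehead centres are erased, just as C6 is in the chosen plan, so the two are equal on that point.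
- Against: the dipole is unsymmetrical, and the substituted alkyne carbon must bond to the benzylic ylide carbon, an orientation that is not assured. The carbenoid in A6 sits next to a benzyloxy group, so oxonium ylide formation and benzyl shift compete with carbonyl ylide formation. A6 needs diazomethane chemistry on a crowded, electron-rich acid. The acidic bridge opening acts on a molecule with a labile C2 ether.
- Comparison: on structure it is more direct. On mechanism it carries two selectivity questions (ylide formation and regiochemistry) against one (ring closure versus alkene migration) for metathesis. On step economy it would win if both selectivities held.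

**Alternative 3:** The cut is a one-carbon excision: C5–C6 and C6–C7, with C6 coming from a carbene. Forward, dichlorocarbene adds to the C1–C2 bond of the methoxynaphthalene in naphthyl flavan A9, and the cyclopropane opens with loss of chloride and chloromethane to chlorobenzotropone A8. The chloride must then be exchanged for hydroxyl and the acetates removed.
- In favour: the stereochemical part is a 2-aryl flavan-3-ol, for which chalcone and dihydroxylation routes are thoroughly established. On reliability of the C2/C3 construction it is better than the chosen plan. The ring expansion itself is a single step.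
- Against: carbene generation under strong base is incompatible with six aryl and alkyl acetates. The carbene must choose one π bond among several electron-rich ones, including ring A. Hydrolysis of a chlorotropone needs forcing acid or base, which invites ring contraction to a naphthoic acid and epimerisation at C2. The 1,6,7,8-tetraoxygenated 3-substituted naphthalene is itself a long synthesis.
- Comparison: on structure it reuses flavonoid chemistry well. On mechanism the carbene step has poorer chemoselectivity than metathesis. On step economy the short endgame is offset by the naphthalene synthesis and the chloride exchange.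

Key step: step 16

Remarks on the chemistry:
- 15 is taken as a purchasable dibenzyl ether of phloroglucinol.
- The C6 oxygen of the metathesis substrate is carried as a free hydroxyl; a silyl ether at this oxygen is kept in reserve.
- The (2R,3R) descriptors of the substrate and product of the key step were checked against the target and need no correction.
- The sense of the tartrate in step 9 (L-(+)-DIPT consuming the (R)-enantiomer of 13) is assigned by analogy with alkyl vinyl carbinols and should be confirmed on the first batch.

## Route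

**Step 1**
Reactants: 1 gallic acid
Product: 2 benzyl 3,4,5-tris(benzyloxy)benzoate
Conditions: BnBr, K2CO3, DMF, 60 °C
Reagents that add atoms: benzyl bromide, BrCc1ccccc1
Why: Williamson etherification of the three phenols and alkylation of the carboxylate in one operation; the ester is reduced in the next step, so its identity does not matter.

**Step 2**
Reactants: 2 benzyl 3,4,5-tris(benzyloxy)benzoate
Product: 3 [3,4,5-tris(benzyloxy)phenyl]methanol
Conditions: LiAlH4, THF, 0 °C → rt
Reagents that add atoms: none
Why: Hydride reduction of the ester to the benzylic alcohol; benzyl ethers are inert.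

**Step 3**
Reactants: 3 [3,4,5-tris(benzyloxy)phenyl]methanol
Product: 4 [3,4,5-tris(benzyloxy)-2-bromophenyl]methanol
Conditions: NBS, CHCl3, 0 °C → rt
Reagents that add atoms: N-bromosuccinimide, O=C1CCC(=O)N1Br
Why: Electrophilic aromatic bromination; the two free ring positions are equivalent and each is activated ortho and para by benzyloxy groups, so only one monobromide can form.

**Step 4**
Reactants: 4 [3,4,5-tris(benzyloxy)-2-bromophenyl]methanol
Product: 5 3,4,5-tris(benzyloxy)-2-bromobenzaldehyde
Conditions: MnO2, CH2Cl2, rt
Reagents that add atoms: none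
Why: Selective oxidation of a benzylic alcohol to the aldehyde without over-oxidation.

**Step 5**
Reactants: 5 3,4,5-tris(benzyloxy)-2-bromobenzaldehyde
Product: 6 1,2,3-tris(benzyloxy)-4-bromo-5-ethenylbenzene
Conditions: Ph3PCH3Br, KOtBu, THF, 0 °C → rt
Reagents that add atoms: methyltriphenylphosphonium bromide, C[P+](c1ccccc1)(c1ccccc1)c1ccccc1.[Br-]
Why: Wittig methylenation of an aromatic aldehyde; the aryl bromide is untouched by the ylide.

**Step 6**
Reactants: 6 1,2,3-tris(benzyloxy)-4-bromo-5-ethenylbenzene
Product: 8 1-[2,3,4-tris(benzyloxy)-6-ethenylphenyl]ethan-1-one, via aryllithium 7 (not isolated)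
Conditions: n-BuLi, THF, −78 °C; MeC(O)N(OMe)Me, −78 → 0 °C
Reagents that add atoms: N-methoxy-N-methylacetamide, CC(=O)N(C)OC
Why: Bromine–lithium exchange is much faster at −78 °C than addition of butyllithium to the styrene; the aryllithium acylates the unhindered Weinreb amide, whose chelated adduct prevents a second addition (Weinreb ketone synthesis).

**Step 7**
Reactants: 8 1-[2,3,4-tris(benzyloxy)-6-ethenylphenyl]ethan-1-one
Product: 9 2-oxo-2-[2,3,4-tris(benzyloxy)-6-ethenylphenyl]acetaldehyde
Conditions: SeO2, 1,4-dioxane–H2O, BHT (cat.), 90 °C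
Reagents that add atoms: selenium dioxide, O=[Se]=O
Why: Riley oxidation of an aryl methyl ketone to the aryl glyoxal through the enol; the vinyl group has no allylic hydrogen and should be spared. The product is handled as its hydrate and dried azeotropically before use.

**Step 8**
Reactants: 10 ethynyl(trimethyl)silane; 11 acrolein
Product: 13 rac-5-(trimethylsilyl)pent-1-en-4-yn-3-ol, via lithium (trimethylsilyl)acetylide 12 (not isolated)
Conditions: n-BuLi, THF, −78 °C; acrolein, −78 °C; aq NH4Cl
Reagents that add atoms: none
Why: A hard lithium acetylide adds 1,2 to acrolein at low temperature, giving the racemic alkynyl vinyl carbinol.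

**Step 9**
Reactants: 13 rac-5-(trimethylsilyl)pent-1-en-4-yn-3-ol
Product: 14 (1S)-1-[(2R)-oxiran-2-yl]-3-(trimethylsilyl)prop-2-yn-1-ol
Conditions: Ti(OiPr)4 (cat.), L-(+)-DIPT, t-BuOOH (0.45 equiv), 4 Å MS, CH2Cl2, −20 °C
Reagents that add atoms: tert-butyl hydroperoxide, CC(C)(C)OO
Why: Sharpless kinetic resolution: the titanium tartrate should epoxidise the (R)-enantiomer of 13 much faster and from the face that gives the erythro epoxy alcohol, so the carbinol carbon and the oxirane carbon (the future chroman C2 and C3) are fixed together by the reagent; unreacted (S)-13 is separated. The carbinol descriptor changes from R to S only because the oxirane carbon outranks the alkynyl group.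

**Step 10**
Reactants: 14 (1S)-1-[(2R)-oxiran-2-yl]-3-(trimethylsilyl)prop-2-yn-1-ol; 15 3,5-bis(benzyloxy)phenol
Product: 16 {(3R)-3-[3,5-bis(benzyloxy)phenoxy]-3-[(2R)-oxiran-2-yl]prop-1-yn-1-yl}(trimethyl)silane
Conditions: PPh3, DIAD, THF, 0 °C → rt
Reagents that add atoms: none
Why: Mitsunobu etherification with inversion at the propargylic carbinol, which converts the erythro epoxy alcohol into the threo aryl ether needed for a cis chroman; the oxirane is stable under these neutral conditions and its carbon keeps its configuration.

**Step 11**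
Reactants: 16 {(3R)-3-[3,5-bis(benzyloxy)phenoxy]-3-[(2R)-oxiran-2-yl]prop-1-yn-1-yl}(trimethyl)silane
Product: 17 (2R,3R)-5,7-bis(benzyloxy)-2-[(trimethylsilyl)ethynyl]-3,4-dihydro-2H-chromen-3-ol
Conditions: (CF3)2CHOH, 0 °C → rt
Reagents that add atoms: none
Why: Intramolecular Friedel–Crafts epoxide–arene cyclisation, promoted by the hydrogen-bond-donor solvent: the ring A carbon ortho to the ether oxygen attacks the unsubstituted epoxide carbon (6-endo), which is the less hindered one and the one not deactivated by the neighbouring aryloxy-bearing carbon. The C3–O bond is not broken and C2 is not involved, so the threo ether gives the cis (2R,3R) chromanol.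

**Step 12**
Reactants: 17 (2R,3R)-5,7-bis(benzyloxy)-2-[(trimethylsilyl)ethynyl]-3,4-dihydro-2H-chromen-3-ol
Product: 19 (2R,3R)-3,5,7-tris(benzyloxy)-2-ethynyl-3,4-dihydro-2H-chromene, via silylalkyne benzyl ether 18 (not isolated)
Conditions: NaH, BnBr, Bu4NI (cat.), DMF, 0 °C → rt; then K2CO3, MeOH, rt
Reagents that add atoms: benzyl bromide, BrCc1ccccc1
Why: Williamson benzylation of the secondary alcohol, then methanolysis of the alkynyl–silicon bond in the same flask; neither operation touches C2 or C3.

**Step 13**
Reactants: 19 (2R,3R)-3,5,7-tris(benzyloxy)-2-ethynyl-3,4-dihydro-2H-chromene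
Product: 20 2-{1-[(2R,3R)-3,5,7-tris(benzyloxy)-3,4-dihydro-2H-chromen-2-yl]ethenyl}-4,4,5,5-tetramethyl-1,3,2-dioxaborolane
Conditions: B2pin2, (SIMes)CuCl (5 mol %), NaOtBu (5 mol %), MeOH, THF, −20 °C → rt
Reagents that add atoms: bis(pinacolato)diboron, CC1(C)OB(OC1(C)C)B1OC(C)(C)C(C)(C)O1
Why: Copper-catalysed protoboration of a terminal alkyne (syn addition of Cu–B, then protonation by methanol); the N-aryl carbene ligand and the electron-withdrawing propargylic oxygen should direct boron to the internal carbon, giving the 1,1-disubstituted alkenylboronate under nearly neutral conditions.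

**Step 14**
Reactants: 20 2-{1-[(2R,3R)-3,5,7-tris(benzyloxy)-3,4-dihydro-2H-chromen-2-yl]ethenyl}-4,4,5,5-tetramethyl-1,3,2-dioxaborolane
Product: 22 2-{2-[(2R,3R)-3,5,7-tris(benzyloxy)-3,4-dihydro-2H-chromen-2-yl]prop-2-en-1-yl}-4,4,5,5-tetramethyl-1,3,2-dioxaborolane, via chloromethyl boronate complex 21 (not isolated)
Conditions: ClCH2I, n-BuLi, THF, −78 °C → rt
Reagents that add atoms: chloroiodomethane, ClCI
Why: Matteson homologation: (chloromethyl)lithium generated in the presence of the boronate adds to boron, and 1,2-migration of the alkenyl group with loss of chloride gives the 2-substituted allylboronate.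

**Step 15**
Reactants: 22 2-{2-[(2R,3R)-3,5,7-tris(benzyloxy)-3,4-dihydro-2H-chromen-2-yl]prop-2-en-1-yl}-4,4,5,5-tetramethyl-1,3,2-dioxaborolane; 9 2-oxo-2-[2,3,4-tris(benzyloxy)-6-ethenylphenyl]acetaldehyde
Product: 24 1-[2,3,4-tris(benzyloxy)-6-ethenylphenyl]-2-hydroxy-4-[(2R,3R)-3,5,7-tris(benzyloxy)-3,4-dihydro-2H-chromen-2-yl]pent-4-en-1-one (both epimers at the carbinol carbon), via O-boryl adduct 23 (not isolated)
Conditions: 4 Å MS, toluene, rt; then H2O
Reagents that add atoms: none
Why: Allylboration through a six-membered cyclic transition state with allyl transposition forms C6–C7 and the C6 carbinol; the aldehyde of 9 is far more electrophilic than its di-ortho-substituted aryl ketone. No base is present, so chroman C2 is safe, and the new carbinol centre is a mixture that is erased in step 17.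

**Step 16**
Reactants: 24 1-[2,3,4-tris(benzyloxy)-6-ethenylphenyl]-2-hydroxy-4-[(2R,3R)-3,5,7-tris(benzyloxy)-3,4-dihydro-2H-chromen-2-yl]pent-4-en-1-one
Product: 25 2,3,4-tris(benzyloxy)-6-hydroxy-8-[(2R,3R)-3,5,7-tris(benzyloxy)-3,4-dihydro-2H-chromen-2-yl]-6,7-dihydro-5H-benzo[7]annulen-5-one (both epimers at C6)
Conditions: second-generation Grubbs catalyst RuCl2(=CHPh)(H2IMes)(PCy3) (10 mol %), 1,4-benzoquinone (20 mol %), toluene (0.002 M), 80 °C
Reagents that add atoms: none
Why: Ring-closing olefin metathesis: the ruthenium benzylidene exchanges onto the unhindered aryl vinyl group, the resulting styrenyl carbene adds across the 1,1-disubstituted alkene in a [2+2] step, and cycloreversion of the ruthenacyclobutane closes the ring and releases a methylidene that leaves as ethene. The closest known reaction type is ring-closing metathesis of 2-vinylaryl ketones with a pendant alkene to benzo-fused cycloheptenones, including closures onto 1,1-disubstituted alkenes that give trisubstituted ring alkenes. The one ring formed is the seven-membered carbocycle, closed by joining the two alkene carbons that the rigid aryl ketone holds five atoms apart; the new C8=C9 bond is cis within the ring by constraint and conjugated with the arene, and loss of ethene makes the closure irreversible. No stereocentre is created: C6 is an inconsequential mixture and the chroman centres lie one and two bonds from the reacting alkene but are not involved in bond changes. The step needs ring closure to win over intermolecular coupling at the styrene, which high dilution and the short tether should secure, and it needs the 1,1-disubstituted alkene not to migrate toward chroman C2, which the hydride scavenger 1,4-benzoquinone and the absence of base should secure. Benzyl ethers, the free hydroxyl and the ketone are tolerated by this catalyst.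

**Step 17**
Reactants: 25 2,3,4-tris(benzyloxy)-6-hydroxy-8-[(2R,3R)-3,5,7-tris(benzyloxy)-3,4-dihydro-2H-chromen-2-yl]-6,7-dihydro-5H-benzo[7]annulen-5-one
Product: 27 2,3,4-tris(benzyloxy)-6-hydroxy-8-[(2R,3R)-3,5,7-tris(benzyloxy)-3,4-dihydro-2H-chromen-2-yl]-5H-benzo[7]annulen-5-one, via annulene-5,6-dione 26 (not isolated)
Conditions: Dess–Martin periodinane, CH2Cl2, 0 °C → rt
Reagents that add atoms: none
Why: Dess–Martin oxidation of the ketol gives the 1,2-dione, whose C7 methylene enolises at once because this makes the aromatic hydroxytropone; both C6 epimers converge and no dehydrogenation step is needed.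

**Step 18**
Reactants: 27 2,3,4-tris(benzyloxy)-6-hydroxy-8-[(2R,3R)-3,5,7-tris(benzyloxy)-3,4-dihydro-2H-chromen-2-yl]-5H-benzo[7]annulen-5-one
Product: 28 2,3,4,6-tetrahydroxy-8-[(2R,3R)-3,5,7-trihydroxy-3,4-dihydro-2H-chromen-2-yl]-5H-benzo[7]annulen-5-one
Conditions: H2 (1 atm), Pd(OH)2/C, THF–MeOH, rt
Reagents that add atoms: none
Why: Hydrogenolysis of six benzyl ethers under neutral conditions, as in flavan-3-ol deprotections, which should leave C2 and C3 untouched; the reaction is stopped at the uptake that corresponds to six benzyl groups.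

## Compound list

1 | gallic acid | O=C(O)c1cc(O)c(O)c(O)c1 | starting material
2 | benzyl 3,4,5-tris(benzyloxy)benzoate | O=C(OCc1ccccc1)c1cc(OCc2ccccc2)c(OCc2ccccc2)c(OCc2ccccc2)c1 | intermediate
3 | [3,4,5-tris(benzyloxy)phenyl]methanol | OCc1cc(OCc2ccccc2)c(OCc2ccccc2)c(OCc2ccccc2)c1 | intermediate
4 | [3,4,5-tris(benzyloxy)-2-bromophenyl]methanol | OCc1cc(OCc2ccccc2)c(OCc2ccccc2)c(OCc2ccccc2)c1Br | intermediate
5 | 3,4,5-tris(benzyloxy)-2-bromobenzaldehyde | O=Cc1cc(OCc2ccccc2)c(OCc2ccccc2)c(OCc2ccccc2)c1Br | intermediate
6 | 1,2,3-tris(benzyloxy)-4-bromo-5-ethenylbenzene | C=Cc1cc(OCc2ccccc2)c(OCc2ccccc2)c(OCc2ccccc2)c1Br | intermediate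
7 | [2,3,4-tris(benzyloxy)-6-ethenylphenyl]lithium | [Li]c1c(C=C)cc(OCc2ccccc2)c(OCc2ccccc2)c1OCc1ccccc1 | intermediate
8 | 1-[2,3,4-tris(benzyloxy)-6-ethenylphenyl]ethan-1-one | CC(=O)c1c(C=C)cc(OCc2ccccc2)c(OCc2ccccc2)c1OCc1ccccc1 | intermediate
9 | 2-oxo-2-[2,3,4-tris(benzyloxy)-6-ethenylphenyl]acetaldehyde | O=CC(=O)c1c(C=C)cc(OCc2ccccc2)c(OCc2ccccc2)c1OCc1ccccc1 | intermediate
10 | ethynyl(trimethyl)silane | C#C[Si](C)(C)C | starting material
11 | acrolein | C=CC=O | starting material
12 | lithium (trimethylsilyl)acetylide | [Li]C#C[Si](C)(C)C | intermediate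
13 | rac-5-(trimethylsilyl)pent-1-en-4-yn-3-ol | C=CC(O)C#C[Si](C)(C)C | intermediate
14 | (1S)-1-[(2R)-oxiran-2-yl]-3-(trimethylsilyl)prop-2-yn-1-ol | C[Si](C)(C)C#C[C@H](O)[C@H]1CO1 | intermediate
15 | 3,5-bis(benzyloxy)phenol | Oc1cc(OCc2ccccc2)cc(OCc2ccccc2)c1 | starting material
16 | {(3R)-3-[3,5-bis(benzyloxy)phenoxy]-3-[(2R)-oxiran-2-yl]prop-1-yn-1-yl}(trimethyl)silane | C[Si](C)(C)C#C[C@@H](Oc1cc(OCc2ccccc2)cc(OCc2ccccc2)c1)[C@H]1CO1 | intermediate
17 | (2R,3R)-5,7-bis(benzyloxy)-2-[(trimethylsilyl)ethynyl]-3,4-dihydro-2H-chromen-3-ol | C[Si](C)(C)C#C[C@H]1Oc2cc(OCc3ccccc3)cc(OCc3ccccc3)c2C[C@H]1O | intermediate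
18 | {[(2R,3R)-3,5,7-tris(benzyloxy)-3,4-dihydro-2H-chromen-2-yl]ethynyl}(trimethyl)silane | C[Si](C)(C)C#C[C@H]1Oc2cc(OCc3ccccc3)cc(OCc3ccccc3)c2C[C@H]1OCc1ccccc1 | intermediate
19 | (2R,3R)-3,5,7-tris(benzyloxy)-2-ethynyl-3,4-dihydro-2H-chromene | C#C[C@H]1Oc2cc(OCc3ccccc3)cc(OCc3ccccc3)c2C[C@H]1OCc1ccccc1 | intermediate
20 | 2-{1-[(2R,3R)-3,5,7-tris(benzyloxy)-3,4-dihydro-2H-chromen-2-yl]ethenyl}-4,4,5,5-tetramethyl-1,3,2-dioxaborolane | C=C(B1OC(C)(C)C(C)(C)O1)[C@H]1Oc2cc(OCc3ccccc3)cc(OCc3ccccc3)c2C[C@H]1OCc1ccccc1 | intermediate
21 | lithium (chloromethyl){1-[(2R,3R)-3,5,7-tris(benzyloxy)-3,4-dihydro-2H-chromen-2-yl]ethenyl}(pinacolato)borate | [Li+].ClC[B-]1(OC(C)(C)C(C)(C)O1)C(=C)[C@H]1Oc2cc(OCc3ccccc3)cc(OCc3ccccc3)c2C[C@H]1OCc1ccccc1 | intermediate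
22 | 2-{2-[(2R,3R)-3,5,7-tris(benzyloxy)-3,4-dihydro-2H-chromen-2-yl]prop-2-en-1-yl}-4,4,5,5-tetramethyl-1,3,2-dioxaborolane | C=C(CB1OC(C)(C)C(C)(C)O1)[C@H]1Oc2cc(OCc3ccccc3)cc(OCc3ccccc3)c2C[C@H]1OCc1ccccc1 | intermediate
23 | 1-[2,3,4-tris(benzyloxy)-6-ethenylphenyl]-2-[(4,4,5,5-tetramethyl-1,3,2-dioxaborolan-2-yl)oxy]-4-[(2R,3R)-3,5,7-tris(benzyloxy)-3,4-dihydro-2H-chromen-2-yl]pent-4-en-1-one | C=Cc1cc(OCc2ccccc2)c(OCc2ccccc2)c(OCc2ccccc2)c1C(=O)C(OB1OC(C)(C)C(C)(C)O1)CC(=C)[C@H]1Oc2cc(OCc3ccccc3)cc(OCc3ccccc3)c2C[C@H]1OCc1ccccc1 | intermediate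
24 | 1-[2,3,4-tris(benzyloxy)-6-ethenylphenyl]-2-hydroxy-4-[(2R,3R)-3,5,7-tris(benzyloxy)-3,4-dihydro-2H-chromen-2-yl]pent-4-en-1-one | C=Cc1cc(OCc2ccccc2)c(OCc2ccccc2)c(OCc2ccccc2)c1C(=O)C(O)CC(=C)[C@H]1Oc2cc(OCc3ccccc3)cc(OCc3ccccc3)c2C[C@H]1OCc1ccccc1 | intermediate
25 | 2,3,4-tris(benzyloxy)-6-hydroxy-8-[(2R,3R)-3,5,7-tris(benzyloxy)-3,4-dihydro-2H-chromen-2-yl]-6,7-dihydro-5H-benzo[7]annulen-5-one | O=C1C(O)CC([C@H]2Oc3cc(OCc4ccccc4)cc(OCc4ccccc4)c3C[C@H]2OCc2ccccc2)=Cc2cc(OCc3ccccc3)c(OCc3ccccc3)c(OCc3ccccc3)c12 | intermediate
26 | 2,3,4-tris(benzyloxy)-8-[(2R,3R)-3,5,7-tris(benzyloxy)-3,4-dihydro-2H-chromen-2-yl]-5H-benzo[7]annulene-5,6(7H)-dione | O=C1C(=O)CC([C@H]2Oc3cc(OCc4ccccc4)cc(OCc4ccccc4)c3C[C@H]2OCc2ccccc2)=Cc2cc(OCc3ccccc3)c(OCc3ccccc3)c(OCc3ccccc3)c12 | intermediate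
27 | 2,3,4-tris(benzyloxy)-6-hydroxy-8-[(2R,3R)-3,5,7-tris(benzyloxy)-3,4-dihydro-2H-chromen-2-yl]-5H-benzo[7]annulen-5-one | O=c1c(O)cc([C@H]2Oc3cc(OCc4ccccc4)cc(OCc4ccccc4)c3C[C@H]2OCc2ccccc2)cc2cc(OCc3ccccc3)c(OCc3ccccc3)c(OCc3ccccc3)c12 | intermediate
28 | 2,3,4,6-tetrahydroxy-8-[(2R,3R)-3,5,7-trihydroxy-3,4-dihydro-2H-chromen-2-yl]-5H-benzo[7]annulen-5-one | O=c1c(O)cc([C@H]2Oc3cc(O)cc(O)c3C[C@H]2O)cc2cc(O)c(O)c(O)c12 | target

## Step count and least certain steps

Total step count: 18. Longest linear sequence: 11 steps (steps 8 to 18; the arene branch, steps 1 to 7 and then 15 to 18, is equally long).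

**Step 16 (key step).** The closure may be slow, because the styrenyl carbene can be held by the neighbouring ketone and hydroxyl and the 1,1-disubstituted alkene is shielded by the branched chroman carbon. This leaves time for hydride-promoted migration of the double bond toward C2, with loss of its configuration, or for intermolecular coupling at the styrene. Fallback: starting from 24, the hydroxyl is silylated (TBSCl, imidazole, DMF) to 1-[2,3,4-tris(benzyloxy)-6-ethenylphenyl]-2-[(tert-butyldimethylsilyl)oxy]-4-[(2R,3R)-3,5,7-tris(benzyloxy)-3,4-dihydro-2H-chromen-2-yl]pent-4-en-1-one F1. With no free chelating hydroxyl and a bulkier C6, F1 is cyclised by the same ruthenium carbene to 2,3,4-tris(benzyloxy)-6-[(tert-butyldimethylsilyl)oxy]-8-[(2R,3R)-3,5,7-tris(benzyloxy)-3,4-dihydro-2H-chromen-2-yl]-6,7-dihydro-5H-benzo[7]annulen-5-one F2. Desilylation with HF·pyridine returns to the route at 25.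

**Step 13.** Boron may be delivered to the terminal carbon instead; from that regioisomer the copper intermediate can eliminate the ring oxygen and open ring C. Fallback: starting from 19, palladium-catalysed Markovnikov hydromethoxycarbonylation (Pd(OAc)2, 2-pyridyldiphenylphosphine, MsOH, CO, MeOH) should give methyl 2-[(2R,3R)-3,5,7-tris(benzyloxy)-3,4-dihydro-2H-chromen-2-yl]prop-2-enoate F3. Reduction with i-Bu2AlH at −78 °C gives 2-[(2R,3R)-3,5,7-tris(benzyloxy)-3,4-dihydro-2H-chromen-2-yl]prop-2-en-1-ol F4, and an Appel reaction (CBr4, PPh3) gives (2R,3R)-3,5,7-tris(benzyloxy)-2-(3-bromoprop-1-en-2-yl)-3,4-dihydro-2H-chromene F5. Indium-mediated Barbier allylation of 9 with F5 in THF–water comes back to the route at 24.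

**Step 9.** The rate difference between the enantiomers of an alkynyl vinyl carbinol may be too small, which would erode the enantiomeric purity of the epoxy alcohol. Fallback: starting from 10 and 11, a catalytic enantioselective alkynylation (Me2Zn, a ProPhenol ligand of the appropriate hand, Ph3PO, toluene) gives (3R)-5-(trimethylsilyl)pent-1-en-4-yn-3-ol F6. The same titanium tartrate epoxidation then acts on F6 as a matched, doubly selecting step and comes back to the route at 14.

**Step 7.** The oxidant may attack the styrene or carry the glyoxal on to the keto acid, and the styrene may polymerise at the temperature needed. Fallback: starting from 6, the aryllithium 7 is acylated with ethyl diethoxyacetate to 2,2-diethoxy-1-[2,3,4-tris(benzyloxy)-6-ethenylphenyl]ethan-1-one F7, and hydrolysis of the acetal with aqueous formic acid comes back to the route at 9.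

**Step 18.** Reduction may continue into the tropolone ring, or the C2–O1 bond may be cleaved, since C2 is activated by the tropolone. Fallback: starting from 27, Lewis-acid dealkylation with BCl3 and pentamethylbenzene as cation scavenger in CH2Cl2 at −78 °C removes the benzyl groups without hydrogen and arrives at 28; this fallback makes no new compound (F0).

## Further compounds

F1 | step 16 | 1-[2,3,4-tris(benzyloxy)-6-ethenylphenyl]-2-[(tert-butyldimethylsilyl)oxy]-4-[(2R,3R)-3,5,7-tris(benzyloxy)-3,4-dihydro-2H-chromen-2-yl]pent-4-en-1-one | C=Cc1cc(OCc2ccccc2)c(OCc2ccccc2)c(OCc2ccccc2)c1C(=O)C(O[Si](C)(C)C(C)(C)C)CC(=C)[C@H]1Oc2cc(OCc3ccccc3)cc(OCc3ccccc3)c2C[C@H]1OCc1ccccc1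
F2 | step 16 | 2,3,4-tris(benzyloxy)-6-[(tert-butyldimethylsilyl)oxy]-8-[(2R,3R)-3,5,7-tris(benzyloxy)-3,4-dihydro-2H-chromen-2-yl]-6,7-dihydro-5H-benzo[7]annulen-5-one | O=C1C(O[Si](C)(C)C(C)(C)C)CC([C@H]2Oc3cc(OCc4ccccc4)cc(OCc4ccccc4)c3C[C@H]2OCc2ccccc2)=Cc2cc(OCc3ccccc3)c(OCc3ccccc3)c(OCc3ccccc3)c12
F3 | step 13 | methyl 2-[(2R,3R)-3,5,7-tris(benzyloxy)-3,4-dihydro-2H-chromen-2-yl]prop-2-enoate | C=C(C(=O)OC)[C@H]1Oc2cc(OCc3ccccc3)cc(OCc3ccccc3)c2C[C@H]1OCc1ccccc1
F4 | step 13 | 2-[(2R,3R)-3,5,7-tris(benzyloxy)-3,4-dihydro-2H-chromen-2-yl]prop-2-en-1-ol | C=C(CO)[C@H]1Oc2cc(OCc3ccccc3)cc(OCc3ccccc3)c2C[C@H]1OCc1ccccc1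
F5 | step 13 | (2R,3R)-3,5,7-tris(benzyloxy)-2-(3-bromoprop-1-en-2-yl)-3,4-dihydro-2H-chromene | C=C(CBr)[C@H]1Oc2cc(OCc3ccccc3)cc(OCc3ccccc3)c2C[C@H]1OCc1ccccc1
F6 | step 9 | (3R)-5-(trimethylsilyl)pent-1-en-4-yn-3-ol | C=C[C@@H](O)C#C[Si](C)(C)C
F7 | step 7 | 2,2-diethoxy-1-[2,3,4-tris(benzyloxy)-6-ethenylphenyl]ethan-1-one | CCOC(OCC)C(=O)c1c(C=C)cc(OCc2ccccc2)c(OCc2ccccc2)c1OCc1ccccc1
F0 | step 18 | none | none
A1 | alternative 1 | 2,3,4,6-tetrakis(benzyloxy)-8-[(3R)-3,5,7-tris(benzyloxy)-2-(trimethylsilyloxy)-3,4-dihydro-2H-chromen-2-yl]-5H-benzo[7]annulen-5-one (either C2 epimer) | O=c1c(OCc2ccccc2)cc(C4(O[Si](C)(C)C)Oc5cc(OCc6ccccc6)cc(OCc6ccccc6)c5C[C@H]4OCc6ccccc6)cc2cc(OCc3ccccc3)c(OCc3ccccc3)c(OCc3ccccc3)c12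
A2 | alternative 1 | 3,5-bis(benzyloxy)-2-(hydroxymethyl)phenol | OCc1c(O)cc(OCc2ccccc2)cc1OCc1ccccc1
A3 | alternative 1 | 3,5-bis(benzyloxy)-6-methylidenecyclohexa-2,4-dien-1-one | C=C1C(=O)C=C(OCc2ccccc2)C=C1OCc1ccccc1
A4 | alternative 1 | 2,3,4,6-tetrakis(benzyloxy)-8-[(Z)-2-(benzyloxy)-1-(trimethylsilyloxy)ethenyl]-5H-benzo[7]annulen-5-one | O=c1c(OCc2ccccc2)cc(/C(O[Si](C)(C)C)=C/OCc2ccccc2)cc2cc(OCc3ccccc3)c(OCc3ccccc3)c(OCc3ccccc3)c12
A5 | alternative 2 | oxygen-bridged benzocycloheptadienone cycloadduct carrying the (2R,3R)-chroman (bridgeheads as a mixture) | O=C1C2C=C([C@H]4Oc5cc(OCc6ccccc6)cc(OCc6ccccc6)c5C[C@H]4O[Si](C)(C)C(C)(C)C)C(O2)c2cc(OCc3ccccc3)c(OCc3ccccc3)c(OCc3ccccc3)c12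
A6 | alternative 2 | 3,4,5-tris(benzyloxy)-2-(2-diazoacetyl)benzaldehyde | O=Cc1cc(OCc2ccccc2)c(OCc2ccccc2)c(OCc2ccccc2)c1C(=O)C=[N+]=[N-]
A7 | alternative 2 | (2R,3R)-5,7-bis(benzyloxy)-3-[(tert-butyldimethylsilyl)oxy]-2-ethynyl-3,4-dihydro-2H-chromene | C#C[C@H]1Oc2cc(OCc3ccccc3)cc(OCc3ccccc3)c2C[C@H]1O[Si](C)(C)C(C)(C)C
A8 | alternative 3 | (2R,3R)-2-[2,3,4-tris(acetyloxy)-6-chloro-5-oxo-5H-benzo[7]annulen-8-yl]-3,4-dihydro-2H-chromene-3,5,7-triyl triacetate | O=c1c(Cl)cc([C@H]4Oc5cc(OC(C)=O)cc(OC(C)=O)c5C[C@H]4OC(C)=O)cc2cc(OC(C)=O)c(OC(C)=O)c(OC(C)=O)c12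
A9 | alternative 3 | (2R,3R)-2-[5,6,7-tris(acetyloxy)-4-methoxynaphthalen-2-yl]-3,4-dihydro-2H-chromene-3,5,7-triyl triacetate | COc1cc([C@H]2Oc3cc(OC(C)=O)cc(OC(C)=O)c3C[C@H]2OC(C)=O)cc2cc(OC(C)=O)c(OC(C)=O)c(OC(C)=O)c12
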